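## Structural features

The target is a germacranolide of the heliangolide type: a ten-membered carbocycle (C1–C10) with a trans-fused α-methylene-γ-butyrolactone across C6–C7 (oxygen on C6, C11–C13 on C7). The ring also carries a trans 1,10-epoxide (methyl on C10), a Z trisubstituted C4=C5 alkene (methyl on C4), an allylic benzoate at C3 and, at C8, the ester of (2S,3R)-2,3-dimethyloxirane-2-carboxylic acid, the epoxide of tiglic acid. C6, C7 and C8 are contiguous stereocentres with O6 trans and O8 cis to the C7 side chain (6α-O, 7β-C, 8β-O); C1 and C10 are adjacent in the epoxide; C3 stands alone between a methylene and the alkene. Fragile groups are the exocyclic enoate (a Michael acceptor), the two epoxides, the esters, which can migrate to a neighbouring hydroxyl, and the 1(10),4-diene, which cyclises across the ring under acid and can undergo Cope rearrangement on strong heating. The real difficulty is the medium ring with one E and one Z trisubstituted alkene in fixed positions, together with the C6–C7–C8 triad, whose relative configuration cannot be left to the conformational bias of a ten-membered ring. The key step exploits the array C6(=O)–C7–C8–C9–C10=C1 with C4=C5 conjugated to C6. This is a cyclodec-5-enone whose C1 and C6 were once bonded in a six-membered ring, so the E C1=C10 bond, the Z C4=C5 bond and the C8 heteroatom stereocentre all follow from one [3,3] shift.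

## Logic of the disconnections

36 to 35: the two C–O bonds of the 1,10-epoxide are cut last. The C1=C10 bond of 35 is the only electron-rich alkene left, so no protecting group is needed; the forward step must attack its peripheral face.

35 to 31 (through 33): the C11=C13 bond is cut. Keeping the Michael acceptor out of the route until the end removes it from every nucleophilic and oxidative step; the forward step must enolise only C11 without letting the enolate reach the C8 ester.

31 to 29 (through 30): the C3 acyl–oxygen bond is cut and the oxygen returned to its benzyl-type ether, which is what survives organometallic and strongly basic steps. The demand is an oxidative deprotection that leaves the allylic alcohol alone.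

29 to 24 and 27: three bonds are cut at once, O6–C12 of the lactone, O8–acyl of the ester and C6–H. One intramolecular hydride transfer from the O8 hemiacetal of 27 sets C6 anti to C8 and leaves the acyl group on O8, so the two hydroxyls are never both free. The demand is that the ten-membered ring accommodates the six-membered transfer array.

24 to 21 and 22: the C7–C11 bond is cut. The free 8-hydroxyl is used as a lithium alkoxide to hold the enolate in a chelate, so C11 enters cis to O8. An alkylation controlled only by a C8 silyl group was set aside, because peripheral attack on the ring-trans enolate with silicon outside should give the C7 epimer.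

21 to 19: the C8–O bond is traced to a C8–Si bond, which can be exchanged for oxygen with retention. The silyl group must be oxidisable without electrophiles that would attack the alkenes, hence the benzyldimethylsilyl group.

19 to 16: the C8–C9 bond is cut and C1–C6 reconnected, which contracts the ten-membered ring to a cyclohexenol with trans alkenyl groups. The gain is the whole medium ring, both alkene geometries and C8 in one step. Checked against 36, 16 and 19 carry the correct 3S centre and 19 the 8R centre, and need no correction.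

16 to 9 and 13: the bond between the carbinol carbon and the silylvinyl unit is cut. The forward addition must come anti to the isopropenyl group and must not enolise the ketone. 13 is traced to 10 and 11 by two successive tin–lithium exchanges.

9 to 8, 7, 6 and 5: the carbonyl is masked as its dimethyl ketal and the C3 oxygen is traced to the ketone of 4. Hydride reduction of 4 is expected to give the hydroxyl cis to isopropenyl (5), so an inversion (5 to 6 to 7) is written in to reach the trans relationship that 16 needs.

4 to 2 and 3: the bond from the isopropenyl group to the ring is cut; an asymmetric conjugate addition to the less substituted enone arm of 2 sets the only stereocentre that is introduced by a catalyst in the main line.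

2 to 1: the ketal carbon is traced to the methoxy-bearing carbon of a phenol; oxidative dearomatisation delivers the cross-conjugated dienone.

27 to 26 and 25: the epoxide C–O bonds are cut to an allylic alcohol, so a catalytic asymmetric epoxidation fixes both centres of the C8 ester before it meets the ring.

## Other disconnections considered

Alternative 1: The C4=C5 and C1=C10 π-bonds are read as the product of a thermal cycloreversion of a bicyclo[2.2.0]hexane, which leads back to photoadduct A3, itself formed from enone A1 and cyclobutene ketal A2 by [2+2] photocycloaddition (C4–C5 and C1–C10 formed; C5–C10 and C1–C4 broken later on heating).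
- In its favour: A3 holds all ten ring carbons, both methyl groups and the oxygens at C3, C6 and C8; it is assembled from two fragments in one step, without base and without medium-ring closure.
- Against it here: the cycloaddition must join a β-substituted enone to a trisubstituted cyclobutene, create two adjacent quaternary carbons with one regiochemistry and add anti to the C8 silyl ether. The opening needs about 200 °C, decides E against Z through a diradical, and competes with Cope equilibration of the diene. C3 and C6 arrive as carbonyls and both must still be reduced selectively on the medium ring.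
- Comparison: both plans make the ring by cleaving a bond of a smaller ring, and on this point they are equal. Alternative 1 is the better in convergence, and it needs no inversion at C3. The chosen plan is better defined mechanistically, since a chair [3,3] shift ties C8 to the alkene geometry, and needs fewer redox corrections after the ring is made.

Alternative 2: The lactone C6–O bond is cut, so the carbocycle is completed first as primary amide A4 and the oxygen is introduced last. The N-iodo amide formed in the flask gives an amidyl radical, 1,5-hydrogen transfer from C6 follows, and the amide oxygen closes onto C6 to give 13-nor lactone A5 after hydrolysis.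
- In its favour: no O6 hydroxyl ever stands free beside O8, and no medium-ring ketone has to be reduced. On both points the alternative is the equal or the better of the chosen plan, which has to solve them by an internal hydride transfer.
- Against it here: the C6–H bond is allylic, so the radical is delocalised over C4–C6, which risks the Z geometry and reaction at C4. The C8–H bond is equally within reach of a 1,5-transfer. Iodine and PhI(OAc)2 under light threaten the epoxides and any remaining alkene. Nothing controls the configuration at C6 except the ring fusion, and C13 is still missing.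
- Comparison: a separate synthesis of the carbocycle without the C6 carbonyl would be needed, and that carbonyl is what drives the ring expansion of the chosen plan, so no steps are saved. Open-shell selectivity replaces a pericyclic step with a predictable topology.

Alternative 3: The C2–C3 and C1–O bonds are cut. Oxime A6 is oxidised with hypochlorite to nitrile oxide A7, which adds across the terminal vinyl group to close the ten-membered ring as isoxazoline A8.
- In its favour: the tertiary C10–O centre comes from the chiral pool, which is better than the chosen plan, where the epoxide configuration rests on the facial selectivity of a late epoxidation. The lactone and the C6–C8 triad can be built on an open chain with acyclic stereocontrol. The isoxazoline stores the C3 carbonyl and the C1 oxygen.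
- Against it here: the ring is closed end to end, with the entropic cost of a ten-membered ring, the need for dilution and competing dimerisation of A7. The conjugated Z unit of A7 may isomerise, and the C1 configuration relative to C10 is open. After the key step, N–O cleavage, reduction at C3 and epoxide closure with inversion still remain.
- Comparison: both plans install ring and oxygen functionality in one step and are equal in that respect. The chosen plan avoids dilution and ring strain in the closing step. Alternative 3 is longer after its key step but safer for the C1/C10 and C6–C8 stereochemistry.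

Key step: step 10

Remarks on the chemistry (assumptions):
- The hydride reduction of 4 is taken to follow the carvone pattern (hydroxyl cis to isopropenyl), so steps 4 and 5 invert that centre.
- The BINAP antipode in step 2 is chosen by the usual facial model for cyclohexenones.
- The C11 configuration of 33 and 34 is left undefined because step 19 erases it.
- (E)-2-Methylbut-2-en-1-ol (25) is taken as a commercial material.

## Steps

Step 1
Reactants: 1 4-methoxy-2-methylphenol
Product: 2 4,4-dimethoxy-2-methylcyclohexa-2,5-dien-1-one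
Conditions: PhI(OAc)2 (1.1 equiv), MeOH, 0 °C
Reagents that add atoms: methanol CO
Why: Oxidative dearomatisation of a para-methoxyphenol; methanol traps the oxidised ring at the methoxy-bearing carbon to give the quinone monoketal, and no stereocentre is formed.

Step 2
Reactants: 2 4,4-dimethoxy-2-methylcyclohexa-2,5-dien-1-one; 3 4,4,5,5-tetramethyl-2-(prop-1-en-2-yl)-1,3,2-dioxaborolane
Product: 4 (5R)-4,4-dimethoxy-2-methyl-5-(prop-1-en-2-yl)cyclohex-2-en-1-one
Conditions: [Rh(OH)((R)-binap)]2 (3 mol %), KOH (0.2 equiv), dioxane/H2O 10:1, 35 °C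
Reagents that add atoms: none
Why: Hayashi–Miyaura asymmetric conjugate addition; the alkenylrhodium species adds to the unsubstituted enone arm because the α-methyl arm is much less reactive, the ligand sets the new centre as R, and the basic medium keeps the ketal intact.

Step 3
Reactants: 4 (5R)-4,4-dimethoxy-2-methyl-5-(prop-1-en-2-yl)cyclohex-2-en-1-one
Product: 5 (1R,5R)-4,4-dimethoxy-2-methyl-5-(prop-1-en-2-yl)cyclohex-2-en-1-ol (hydroxyl cis to isopropenyl)
Conditions: NaBH4, CeCl3·7H2O, MeOH, −78 to 0 °C
Reagents that add atoms: none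
Why: Luche 1,2-reduction; as with carvone-type 5-substituted enones the hydride should arrive on the face that leaves the hydroxyl cis to isopropenyl, which is the wrong epimer for C3 and is inverted in step 4.

Step 4
Reactants: 5 (1R,5R)-4,4-dimethoxy-2-methyl-5-(prop-1-en-2-yl)cyclohex-2-en-1-ol
Product: 6 (1S,5R)-4,4-dimethoxy-2-methyl-5-(prop-1-en-2-yl)cyclohex-2-en-1-yl 4-nitrobenzoate (ester trans to isopropenyl)
Conditions: PPh3, DIAD, 4-O2NC6H4CO2H, THF, 0 °C to rt
Reagents that add atoms: 4-nitrobenzoic acid O=C(O)c1ccc(cc1)[N+](=O)[O-]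
Why: Mitsunobu inversion of a secondary allylic alcohol; SN2 displacement of the oxyphosphonium group by the carboxylate gives the 1S ester, and SN2′ attack is blocked by the adjacent quaternary ketal carbon.

Step 5
Reactants: 6 (1S,5R)-4,4-dimethoxy-2-methyl-5-(prop-1-en-2-yl)cyclohex-2-en-1-yl 4-nitrobenzoate
Product: 7 (1S,5R)-4,4-dimethoxy-2-methyl-5-(prop-1-en-2-yl)cyclohex-2-en-1-ol (hydroxyl trans to isopropenyl)
Conditions: K2CO3, MeOH, 0 °C to rt
Reagents that add atoms: none
Why: Base-catalysed methanolysis of the activated aryl ester; ketal and stereocentres are untouched.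

Step 6
Reactants: 7 (1S,5R)-4,4-dimethoxy-2-methyl-5-(prop-1-en-2-yl)cyclohex-2-en-1-ol
Product: 8 1-methoxy-4-({[(1S,5R)-4,4-dimethoxy-2-methyl-5-(prop-1-en-2-yl)cyclohex-2-en-1-yl]oxy}methyl)benzene
Conditions: NaH, 4-MeOC6H4CH2Cl, Bu4NI (cat.), THF/DMF, 0 °C to rt
Reagents that add atoms: 4-methoxybenzyl chloride COc1ccc(CCl)cc1
Why: Williamson etherification of the sodium alkoxide; the 4-methoxybenzyl ether withstands organolithium, KH, amide bases and peroxide and is removed oxidatively later.

Step 7
Reactants: 8 1-methoxy-4-({[(1S,5R)-4,4-dimethoxy-2-methyl-5-(prop-1-en-2-yl)cyclohex-2-en-1-yl]oxy}methyl)benzene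
Product: 9 (4S,6R)-4-(4-methoxybenzyloxy)-3-methyl-6-(prop-1-en-2-yl)cyclohex-2-en-1-one
Conditions: PPTS (cat.), acetone/H2O 10:1, rt; used at once
Reagents that add atoms: water O
Why: Mild acid hydrolysis of the allylic dimethyl ketal through a stabilised oxocarbenium ion; it is done only after C3 is reduced and protected so that aromatisation is excluded, and the trans 4,6-isomer (ether pseudoaxial beside the ring methyl, isopropenyl equatorial) should be the stable epimer.

Step 8
Reactants: 10 (E)-1,2-bis(tributylstannyl)ethene; 11 benzyl(chloro)dimethylsilane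
Product: 13 benzyl(dimethyl)[(E)-2-(tributylstannyl)ethenyl]silane, via (E)-2-(tributylstannyl)ethenyllithium 12 (not isolated)
Conditions: n-BuLi (1.0 equiv), THF, −78 °C; then 11, −78 °C to rt
Reagents that add atoms: none
Why: Tin–lithium exchange at one terminus of the distannane and silylation of the vinyllithium, both with retention of the E geometry.

Step 9
Reactants: 13 benzyl(dimethyl)[(E)-2-(tributylstannyl)ethenyl]silane; 9 (4S,6R)-4-(4-methoxybenzyloxy)-3-methyl-6-(prop-1-en-2-yl)cyclohex-2-en-1-one
Product: 16 (1R,4S,6R)-1-[(E)-2-(benzyldimethylsilyl)ethenyl]-4-(4-methoxybenzyloxy)-3-methyl-6-(prop-1-en-2-yl)cyclohex-2-en-1-ol, via (E)-2-(benzyldimethylsilyl)ethenyllithium 14 (not isolated), via dichloro[(E)-2-(benzyldimethylsilyl)ethenyl]cerium 15 (not isolated)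
Conditions: 13, n-BuLi, THF, −78 °C; CeCl3 (dried), −78 °C; then 9, −78 °C; aq. NH4Cl
Reagents that add atoms: none
Why: Second tin–lithium exchange, transmetallation to the organocerium reagent and 1,2-addition; the weakly basic cerium reagent avoids enolisation of the α-isopropenyl ketone and conjugate addition, and entry anti to the adjacent isopropenyl group should set C1 as R with the two alkenyl groups trans.

Step 10
Reactants: 16 (1R,4S,6R)-1-[(E)-2-(benzyldimethylsilyl)ethenyl]-4-(4-methoxybenzyloxy)-3-methyl-6-(prop-1-en-2-yl)cyclohex-2-en-1-ol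
Product: 19 (3S,8R)-8-(benzyldimethylsilyl)-3-(4-methoxybenzyloxy)-4,10-dimethylcyclodeca-1(10)E,4Z-dien-6-one (germacrane numbering), via potassium cyclohexenolate 17 (not isolated), via potassium dienolate 18 (not isolated)
Conditions: KH (5 equiv), 18-crown-6 (1.5 equiv), degassed THF, 0 °C to rt; then aq. NH4Cl, −78 °C
Reagents that add atoms: none
Why: Deprotonation gives alkoxide 17, whose oxyanion weakens the bond between the carbinol carbon and the isopropenyl-bearing carbon and accelerates a concerted [3,3] shift (anionic oxy-Cope rearrangement); the closest known class is the rearrangement of trans-1,2-dialkenylcyclohexanols to cyclodec-5-enones. Only the chair transition state with both ring bonds equatorial brings the trans alkenyl termini together, so C8–C9 forms as C1–C6 breaks and the ten-membered ring arises by expansion of the six-membered ring, not by end-to-end closure. In that chair the ring residue on the isopropenyl carbon is equatorial, which makes the new C1=C10 bond E, while the C4=C5 bond inherited from the cyclohexene stays Z. The E vinylsilane places silicon equatorial at the reacting terminus, and together with the R configuration of the isopropenyl carbon this fixes C8 as R (8β-silyl), so chirality is relayed from a centre that the same step destroys. The selectivity needed is chair over boat and one sense of the chair; both are secured by the trans arrangement of the alkenyl groups and the E geometry of the silane. The product is the β-silyl enolate 18, in which silicon cannot leave as a β-alkoxy group would, and protonation at C7 at low temperature gives 19.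

Step 11
Reactants: 19 (3S,8R)-8-(benzyldimethylsilyl)-3-(4-methoxybenzyloxy)-4,10-dimethylcyclodeca-1(10)E,4Z-dien-6-one
Product: 21 (3S,8R)-8-hydroxy-3-(4-methoxybenzyloxy)-4,10-dimethylcyclodeca-1(10)E,4Z-dien-6-one, via fluorodimethylsilyl ketone 20 (not isolated)
Conditions: Bu4NF, THF, 0 °C; then 30% H2O2, KHCO3, MeOH, rt
Reagents that add atoms: hydrogen peroxide OO
Why: Tamao oxidation of the benzyldimethylsilyl group; fluoride removes the benzyl group and basic peroxide moves C8 from silicon to oxygen with retention, giving the 8β-alcohol without the electrophilic reagents that an arylsilane would need and that the alkenes would not survive.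

Step 12
Reactants: 21 (3S,8R)-8-hydroxy-3-(4-methoxybenzyloxy)-4,10-dimethylcyclodeca-1(10)E,4Z-dien-6-one; 22 prop-2-en-1-yl 2-bromoacetate
Product: 24 prop-2-en-1-yl 2-[(3S,7R,8R)-8-hydroxy-3-(4-methoxybenzyloxy)-4,10-dimethyl-6-oxocyclodeca-1(10)E,4Z-dien-7-yl]acetate (side chain cis to the 8-hydroxyl), via dilithium alkoxide enolate 23 (not isolated)
Conditions: LiN(iPr)2 (2.2 equiv), THF, −78 °C; 22, −78 to −45 °C; AcOH quench at −78 °C
Reagents that add atoms: none
Why: Fráter–Seebach-type alkylation of the aldolate dianion; lithium bridges the alkoxide and the enolate oxygen so that O8 eclipses the enolate, C9 lies on one face and the electrophile enters from the other, peripheral face, which puts C11 cis to O8 on the ring (acyclic descriptor anti). C7 is the only enolisable position of the enone.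

Step 13
Reactants: 25 (E)-2-methylbut-2-en-1-ol
Product: 26 [(2R,3R)-2,3-dimethyloxiran-2-yl]methanol
Conditions: Ti(OiPr)4 (10 mol %), D-(−)-diisopropyl tartrate (12 mol %), t-BuOOH, 4 Å molecular sieves, CH2Cl2, −20 °C
Reagents that add atoms: tert-butyl hydroperoxide CC(C)(C)OO
Why: Sharpless asymmetric epoxidation of an E trisubstituted allylic alcohol; the D-(−)-tartrate catalyst delivers oxygen to the face that gives the 2R,3R epoxy alcohol.

Step 14
Reactants: 26 [(2R,3R)-2,3-dimethyloxiran-2-yl]methanol
Product: 27 (2S,3R)-2,3-dimethyloxirane-2-carbaldehyde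
Conditions: TEMPO (10 mol %), PhI(OAc)2, CH2Cl2, rt; NaHCO3 wash, bulb-to-bulb distillation, kept as a THF solution
Reagents that add atoms: none
Why: Oxoammonium-mediated oxidation of the primary alcohol; the α-carbon is quaternary so nothing can epimerise, and the descriptor at C2 changes only because the CIP priorities change.

Step 15
Reactants: 24 prop-2-en-1-yl 2-[(3S,7R,8R)-8-hydroxy-3-(4-methoxybenzyloxy)-4,10-dimethyl-6-oxocyclodeca-1(10)E,4Z-dien-7-yl]acetate; 27 (2S,3R)-2,3-dimethyloxirane-2-carbaldehyde
Product: 29 8β-[(2S,3R)-2,3-dimethyloxirane-2-carbonyloxy]-3β-(4-methoxybenzyloxy)-13-norgermacra-1(10)E,4Z-dien-6α,12-olide (3S,6R,7R,8R), via 6α-hydroxy allyl ester 28 (not isolated)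
Conditions: SmI2 (0.3 equiv), 27 (5 equiv), THF, −10 °C; then rt; aq. NaHCO3
Reagents that add atoms: none
Why: Evans–Tishchenko reduction; the hemiacetal of O8 and 27, held on trivalent samarium together with the C6 carbonyl, transfers its hydride through a six-membered chair, so C6 becomes the 1,3-anti (6α) alcohol and the acyl group stays on O8. The samarium alkoxide at O6 should then close onto the adjacent allyl ester to give the trans-fused γ-lactone, so the two hydroxyls never have to be distinguished.

Step 16
Reactants: 29 8β-[(2S,3R)-2,3-dimethyloxirane-2-carbonyloxy]-3β-(4-methoxybenzyloxy)-13-norgermacra-1(10)E,4Z-dien-6α,12-olide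
Product: 30 3β-hydroxy-8β-[(2S,3R)-2,3-dimethyloxirane-2-carbonyloxy]-13-norgermacra-1(10)E,4Z-dien-6α,12-olide
Conditions: DDQ (1.2 equiv), CH2Cl2/pH 7 buffer, 0 °C
Reagents that add atoms: none
Why: Oxidative cleavage of the 4-methoxybenzyl ether through its benzylic oxocarbenium ion, hydrolysed by the buffer; esters, lactone and epoxide are inert.

Step 17
Reactants: 30 3β-hydroxy-8β-[(2S,3R)-2,3-dimethyloxirane-2-carbonyloxy]-13-norgermacra-1(10)E,4Z-dien-6α,12-olide
Product: 31 3β-benzoyloxy-8β-[(2S,3R)-2,3-dimethyloxirane-2-carbonyloxy]-13-norgermacra-1(10)E,4Z-dien-6α,12-olide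
Conditions: BzCl, pyridine, DMAP (cat.), CH2Cl2, 0 °C
Reagents that add atoms: benzoyl chloride O=C(Cl)c1ccccc1
Why: Acylation of the secondary allylic alcohol through the acylpyridinium ion, with retention at C3.

Step 18
Reactants: 31 3β-benzoyloxy-8β-[(2S,3R)-2,3-dimethyloxirane-2-carbonyloxy]-13-norgermacra-1(10)E,4Z-dien-6α,12-olide
Product: 33 3β-benzoyloxy-13-(dimethylamino)-8β-[(2S,3R)-2,3-dimethyloxirane-2-carbonyloxy]germacra-1(10)E,4Z-dien-6α,12-olide (both C11 epimers), via trimethylsilyl ketene acetal 32 (not isolated)
Conditions: LiN(SiMe3)2 added to 31 and Me3SiCl, THF, −78 °C; then [CH2=NMe2]I, CH2Cl2, rt; aq. NaHCO3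
Reagents that add atoms: dimethylmethyleneiminium iodide C=[N+](C)C.[I-]
Why: Mukaiyama–Mannich reaction; C11 is the only enolisable position, and silylating the enolate as it forms avoids a long-lived lactone enolate next to the C8 ester, which could otherwise attack that ester. The ketene acetal then adds to the iminium salt to install C13.

Step 19
Reactants: 33 3β-benzoyloxy-13-(dimethylamino)-8β-[(2S,3R)-2,3-dimethyloxirane-2-carbonyloxy]germacra-1(10)E,4Z-dien-6α,12-olide
Product: 35 3β-benzoyloxy-8β-[(2S,3R)-2,3-dimethyloxirane-2-carbonyloxy]germacra-1(10)E,4Z,11(13)-trien-6α,12-olide, via trimethylammonium iodide 34 (not isolated)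
Conditions: MeI, THF, rt; then aq. NaHCO3, EtOAc, rt
Reagents that add atoms: none
Why: Quaternisation of the amine and β-elimination of trimethylamine under bicarbonate give the exocyclic enoate.

Step 20
Reactants: 35 3β-benzoyloxy-8β-[(2S,3R)-2,3-dimethyloxirane-2-carbonyloxy]germacra-1(10)E,4Z,11(13)-trien-6α,12-olide
Product: 36 1β,10α-epoxy-3β-benzoyloxy-8β-[(2S,3R)-2,3-dimethyloxirane-2-carbonyloxy]germacra-4Z,11(13)-dien-6α,12-olide (CNP0324463.4)
Conditions: mCPBA (1.1 equiv), NaHCO3, CH2Cl2, 0 °C
Reagents that add atoms: 3-chloroperoxybenzoic acid O=C(OO)c1cccc(Cl)c1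
Why: Prilezhaev epoxidation; the strained E C1=C10 alkene is the most electron-rich π-bond (C4=C5 is flanked by two acyloxy-bearing carbons and C11=C13 is conjugated), and attack on its peripheral face with C14 on the β side should give the 1R,10R (1β,10α) epoxide.

## Compound list

1 | 4-methoxy-2-methylphenol | COc1ccc(O)c(C)c1 | starting material
2 | 4,4-dimethoxy-2-methylcyclohexa-2,5-dien-1-one | CC1=CC(OC)(OC)C=CC1=O | intermediate
3 | 4,4,5,5-tetramethyl-2-(prop-1-en-2-yl)-1,3,2-dioxaborolane | CC(=C)B1OC(C)(C)C(C)(C)O1 | starting material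
4 | (5R)-4,4-dimethoxy-2-methyl-5-(prop-1-en-2-yl)cyclohex-2-en-1-one | CC(=C)[C@H]1CC(=O)C(C)=CC1(OC)OC | intermediate
5 | (1R,5R)-4,4-dimethoxy-2-methyl-5-(prop-1-en-2-yl)cyclohex-2-en-1-ol | CC(=C)[C@H]1C[C@@H](O)C(C)=CC1(OC)OC | intermediate
6 | (1S,5R)-4,4-dimethoxy-2-methyl-5-(prop-1-en-2-yl)cyclohex-2-en-1-yl 4-nitrobenzoate | CC(=C)[C@H]1C[C@H](OC(=O)c2ccc(cc2)[N+](=O)[O-])C(C)=CC1(OC)OC | intermediate
7 | (1S,5R)-4,4-dimethoxy-2-methyl-5-(prop-1-en-2-yl)cyclohex-2-en-1-ol | CC(=C)[C@H]1C[C@H](O)C(C)=CC1(OC)OC | intermediate
8 | 1-methoxy-4-({[(1S,5R)-4,4-dimethoxy-2-methyl-5-(prop-1-en-2-yl)cyclohex-2-en-1-yl]oxy}methyl)benzene | CC(=C)[C@H]1C[C@H](OCc2ccc(OC)cc2)C(C)=CC1(OC)OC | intermediate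
9 | (4S,6R)-4-(4-methoxybenzyloxy)-3-methyl-6-(prop-1-en-2-yl)cyclohex-2-en-1-one | CC(=C)[C@H]1C[C@H](OCc2ccc(OC)cc2)C(C)=CC1=O | intermediate
10 | (E)-1,2-bis(tributylstannyl)ethene | CCCC[Sn](CCCC)(CCCC)/C=C/[Sn](CCCC)(CCCC)CCCC | starting material
11 | benzyl(chloro)dimethylsilane | C[Si](C)(Cl)Cc1ccccc1 | starting material
12 | (E)-2-(tributylstannyl)ethenyllithium | [Li]/C=C/[Sn](CCCC)(CCCC)CCCC | intermediate
13 | benzyl(dimethyl)[(E)-2-(tributylstannyl)ethenyl]silane | CCCC[Sn](CCCC)(CCCC)/C=C/[Si](C)(C)Cc1ccccc1 | intermediate
14 | (E)-2-(benzyldimethylsilyl)ethenyllithium | [Li]/C=C/[Si](C)(C)Cc1ccccc1 | intermediate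
15 | dichloro[(E)-2-(benzyldimethylsilyl)ethenyl]cerium | Cl[Ce](Cl)/C=C/[Si](C)(C)Cc1ccccc1 | intermediate
16 | (1R,4S,6R)-1-[(E)-2-(benzyldimethylsilyl)ethenyl]-4-(4-methoxybenzyloxy)-3-methyl-6-(prop-1-en-2-yl)cyclohex-2-en-1-ol | CC(=C)[C@H]1C[C@H](OCc2ccc(OC)cc2)C(C)=C[C@]1(O)/C=C/[Si](C)(C)Cc1ccccc1 | intermediate
17 | potassium alkoxide of 16 | CC(=C)[C@H]1C[C@H](OCc2ccc(OC)cc2)C(C)=C[C@]1([O-])/C=C/[Si](C)(C)Cc1ccccc1.[K+] | intermediate
18 | potassium C6,C7-enolate of 19 (oxygen cis to C8) | [K+].C1/C=C(\C)C[C@@H]([Si](C)(C)Cc2ccccc2)/C=C(\[O-])/C=C(/C)[C@H]1OCc1ccc(OC)cc1 | intermediate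
19 | (3S,8R)-8-(benzyldimethylsilyl)-3-(4-methoxybenzyloxy)-4,10-dimethylcyclodeca-1(10)E,4Z-dien-6-one | O=C1/C=C(/C)[C@@H](OCc2ccc(OC)cc2)C/C=C(\C)C[C@@H]([Si](C)(C)Cc2ccccc2)C1 | intermediate
20 | (3S,8R)-8-(fluorodimethylsilyl)-3-(4-methoxybenzyloxy)-4,10-dimethylcyclodeca-1(10)E,4Z-dien-6-one | O=C1/C=C(/C)[C@@H](OCc2ccc(OC)cc2)C/C=C(\C)C[C@@H]([Si](C)(C)F)C1 | intermediate
21 | (3S,8R)-8-hydroxy-3-(4-methoxybenzyloxy)-4,10-dimethylcyclodeca-1(10)E,4Z-dien-6-one | O=C1/C=C(/C)[C@@H](OCc2ccc(OC)cc2)C/C=C(\C)C[C@@H](O)C1 | intermediate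
22 | prop-2-en-1-yl 2-bromoacetate | C=CCOC(=O)CBr | starting material
23 | dilithium alkoxide enolate of 21 | [Li+].[Li+].C1/C=C(\C)C[C@@H]([O-])/C=C(\[O-])/C=C(/C)[C@H]1OCc1ccc(OC)cc1 | intermediate
24 | prop-2-en-1-yl 2-[(3S,7R,8R)-8-hydroxy-3-(4-methoxybenzyloxy)-4,10-dimethyl-6-oxocyclodeca-1(10)E,4Z-dien-7-yl]acetate | O=C1/C=C(/C)[C@@H](OCc2ccc(OC)cc2)C/C=C(\C)C[C@@H](O)[C@H]1CC(=O)OCC=C | intermediate
25 | (E)-2-methylbut-2-en-1-ol | C/C=C(\C)CO | starting material
26 | [(2R,3R)-2,3-dimethyloxiran-2-yl]methanol | OC[C@@]1(C)O[C@@H]1C | intermediate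
27 | (2S,3R)-2,3-dimethyloxirane-2-carbaldehyde | O=C[C@@]1(C)O[C@@H]1C | intermediate
28 | prop-2-en-1-yl 2-{6α-hydroxy-8β-[(2S,3R)-2,3-dimethyloxirane-2-carbonyloxy]-3β-(4-methoxybenzyloxy)-4,10-dimethylcyclodeca-1(10)E,4Z-dien-7β-yl}acetate | O[C@@H]1/C=C(/C)[C@@H](OCc2ccc(OC)cc2)C/C=C(\C)C[C@@H](OC(=O)[C@@]2(C)O[C@@H]2C)[C@H]1CC(=O)OCC=C | intermediate
29 | 8β-[(2S,3R)-2,3-dimethyloxirane-2-carbonyloxy]-3β-(4-methoxybenzyloxy)-13-norgermacra-1(10)E,4Z-dien-6α,12-olide | C1C(=O)O[C@@H]2/C=C(/C)[C@@H](OCc3ccc(OC)cc3)C/C=C(\C)C[C@@H](OC(=O)[C@@]3(C)O[C@@H]3C)[C@@H]12 | intermediate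
30 | 3β-hydroxy-8β-[(2S,3R)-2,3-dimethyloxirane-2-carbonyloxy]-13-norgermacra-1(10)E,4Z-dien-6α,12-olide | C1C(=O)O[C@@H]2/C=C(/C)[C@@H](O)C/C=C(\C)C[C@@H](OC(=O)[C@@]3(C)O[C@@H]3C)[C@@H]12 | intermediate
31 | 3β-benzoyloxy-8β-[(2S,3R)-2,3-dimethyloxirane-2-carbonyloxy]-13-norgermacra-1(10)E,4Z-dien-6α,12-olide | C1C(=O)O[C@@H]2/C=C(/C)[C@@H](OC(=O)c3ccccc3)C/C=C(\C)C[C@@H](OC(=O)[C@@]3(C)O[C@@H]3C)[C@@H]12 | intermediate
32 | trimethylsilyl ketene acetal of 31 | C1=C(O[Si](C)(C)C)O[C@@H]2/C=C(/C)[C@@H](OC(=O)c3ccccc3)C/C=C(\C)C[C@@H](OC(=O)[C@@]3(C)O[C@@H]3C)[C@@H]12 | intermediate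
33 | 3β-benzoyloxy-13-(dimethylamino)-8β-[(2S,3R)-2,3-dimethyloxirane-2-carbonyloxy]germacra-1(10)E,4Z-dien-6α,12-olide (C11 undefined) | CN(C)CC1C(=O)O[C@@H]2/C=C(/C)[C@@H](OC(=O)c3ccccc3)C/C=C(\C)C[C@@H](OC(=O)[C@@]3(C)O[C@@H]3C)[C@@H]12 | intermediate
34 | trimethylammonium iodide of 33 (C11 undefined) | C[N+](C)(C)CC1C(=O)O[C@@H]2/C=C(/C)[C@@H](OC(=O)c3ccccc3)C/C=C(\C)C[C@@H](OC(=O)[C@@]3(C)O[C@@H]3C)[C@@H]12.[I-] | intermediate
35 | 3β-benzoyloxy-8β-[(2S,3R)-2,3-dimethyloxirane-2-carbonyloxy]germacra-1(10)E,4Z,11(13)-trien-6α,12-olide | C=C1C(=O)O[C@@H]2/C=C(/C)[C@@H](OC(=O)c3ccccc3)C/C=C(\C)C[C@@H](OC(=O)[C@@]3(C)O[C@@H]3C)[C@@H]12 | intermediate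
36 | 1β,10α-epoxy-3β-benzoyloxy-8β-[(2S,3R)-2,3-dimethyloxirane-2-carbonyloxy]germacra-4Z,11(13)-dien-6α,12-olide (CNP0324463.4) | C=C1C(=O)O[C@@H]2/C=C(/C)[C@@H](OC(=O)c3ccccc3)C[C@H]3O[C@]3(C)C[C@@H](OC(=O)[C@@]3(C)O[C@@H]3C)[C@@H]12 | target

## Step count and least certain steps

Total step count: 20. Longest linear sequence: 17 (steps 1–7, 9–12 and 15–20, from 1 to 36); step 8 and steps 13–14 are side branches.

Step 10 (key step). The most likely failure is degradation before or after the shift under the naked-potassium conditions. The enolate oxygen sits cis to C8 and within reach of silicon, so it can attack the benzylsilane and cleave the benzyl–silicon bond; the alkoxide can also fragment in competition with the rearrangement. Fallback from 16 to 19 without a free oxyanion: silylation (Me3SiCl, imidazole, DMF) gives the trimethylsilyl ether F1; a thermal siloxy-Cope rearrangement of the same chair topology (degassed decalin, base-washed sealed tube, about 200 °C) gives the trimethylsilyl enol ether F2; K2CO3 in MeOH cleaves F2 to 19.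

Step 12. The most likely failure is premature closure of the O8 lithium alkoxide onto the new allyl ester (transesterification to a cis-fused lactone through O8) while the alkylation is still warming. That would remove the hydroxyl needed in step 15. Fallback from 21 to 29 with a carboxyl surrogate that an alkoxide does not attack: the same dianion is alkylated with bromoacetonitrile to give the 7β-cyanomethyl ketone F3; the Evans–Tishchenko reduction with 27 gives the 6α-hydroxy 8β-ester nitrile F4; neutral hydration with [PtH(PMe2OH)(PMe2O)2H] in aqueous ethanol gives the primary amide F5; PPTS in toluene closes F5 onto O6 with loss of ammonia to give 29.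

Step 15. The most likely failure is acyl migration from O8 to O6 on warming, in competition with closure of the samarium alkoxide onto the allyl ester. Slow hydride transfer with the hindered α-quaternary aldehyde would make this worse. Fallback from 24 to 29 that separates reduction from lactonisation: the reaction is quenched at −10 °C and 28 is isolated; Pd(PPh3)4 and morpholine (zerovalent palladium, neutral) remove the allyl group to give the hydroxy acid F6; EDC·HCl with catalytic DMAP closes F6 onto the only free hydroxyl to give 29.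

Step 9. The most likely failure is poor facial selectivity. In the favoured conformer of 9 the pseudoaxial ether at C4 lies on the face from which the reagent must come, so axial attack cis to isopropenyl may compete and give the cis-dialkenyl carbinol. Fallback from 7 to 16 that turns the oxygen into a directing group: PPTS in aqueous acetone converts 7 into the hydroxy enone F7; its magnesium alkoxide (i-PrMgCl, 1 equiv) is treated with 15, with delivery syn to the alkoxide, to give the diol F8; NaH (1 equiv), 4-methoxybenzyl chloride and Bu4NI at −20 °C etherify the secondary hydroxyl of F8 selectively to give 16.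

Step 20. The most likely failure is attack on the wrong face of C1=C10 if a ring conformer with C14 on the α side is populated, or partial reaction at C4=C5. Fallback from 35 to 36 under reagent control instead of substrate control: Shi epoxidation with the D-fructose-derived ketone, KHSO5 and K2CO3 buffer in MeCN/dimethoxymethane/H2O at 0 °C. The chiral dioxirane selects the face of the E trisubstituted alkene that gives the R,R epoxide and ignores the electron-poor alkenes. This fallback makes no new compound (F0).

## Further compounds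

F1 | step 10 | trimethylsilyl ether of 16 | CC(=C)[C@H]1C[C@H](OCc2ccc(OC)cc2)C(C)=C[C@]1(O[Si](C)(C)C)/C=C/[Si](C)(C)Cc1ccccc1
F2 | step 10 | trimethylsilyl enol ether of 19 (C6=C7, oxygen cis to C8) | C1/C=C(\C)C[C@@H]([Si](C)(C)Cc2ccccc2)/C=C(\O[Si](C)(C)C)/C=C(/C)[C@H]1OCc1ccc(OC)cc1
F3 | step 12 | 2-[(3S,7R,8R)-8-hydroxy-3-(4-methoxybenzyloxy)-4,10-dimethyl-6-oxocyclodeca-1(10)E,4Z-dien-7-yl]acetonitrile | O=C1/C=C(/C)[C@@H](OCc2ccc(OC)cc2)C/C=C(\C)C[C@@H](O)[C@H]1CC#N
F4 | step 12 | 2-{6α-hydroxy-8β-[(2S,3R)-2,3-dimethyloxirane-2-carbonyloxy]-3β-(4-methoxybenzyloxy)-4,10-dimethylcyclodeca-1(10)E,4Z-dien-7β-yl}acetonitrile | O[C@@H]1/C=C(/C)[C@@H](OCc2ccc(OC)cc2)C/C=C(\C)C[C@@H](OC(=O)[C@@]2(C)O[C@@H]2C)[C@H]1CC#N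
F5 | step 12 | 2-{6α-hydroxy-8β-[(2S,3R)-2,3-dimethyloxirane-2-carbonyloxy]-3β-(4-methoxybenzyloxy)-4,10-dimethylcyclodeca-1(10)E,4Z-dien-7β-yl}acetamide | O[C@@H]1/C=C(/C)[C@@H](OCc2ccc(OC)cc2)C/C=C(\C)C[C@@H](OC(=O)[C@@]2(C)O[C@@H]2C)[C@H]1CC(N)=O
F6 | step 15 | 2-{6α-hydroxy-8β-[(2S,3R)-2,3-dimethyloxirane-2-carbonyloxy]-3β-(4-methoxybenzyloxy)-4,10-dimethylcyclodeca-1(10)E,4Z-dien-7β-yl}acetic acid | O[C@@H]1/C=C(/C)[C@@H](OCc2ccc(OC)cc2)C/C=C(\C)C[C@@H](OC(=O)[C@@]2(C)O[C@@H]2C)[C@H]1CC(=O)O
F7 | step 9 | (4S,6R)-4-hydroxy-3-methyl-6-(prop-1-en-2-yl)cyclohex-2-en-1-one | CC(=C)[C@H]1C[C@H](O)C(C)=CC1=O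
F8 | step 9 | (1R,4S,6R)-1-[(E)-2-(benzyldimethylsilyl)ethenyl]-3-methyl-6-(prop-1-en-2-yl)cyclohex-2-ene-1,4-diol | CC(=C)[C@H]1C[C@H](O)C(C)=C[C@]1(O)/C=C/[Si](C)(C)Cc1ccccc1
F0 | step 20 | none | none
A1 | alternative 1 | tert-butyl 2-[6-(tert-butyldimethylsilyloxy)-4-methyl-2-oxocyclohex-3-en-1-yl]acetate with the C7 and C8 configuration of the target | O=C1C=C(C)C[C@@H](O[Si](C)(C)C(C)(C)C)[C@H]1CC(=O)OC(C)(C)C
A2 | alternative 1 | 3,3-dimethoxy-2-methylcyclobut-1-ene | CC1=CCC1(OC)OC
A3 | alternative 1 | cis-anti-cis tricyclic photoadduct | O=C1[C@@H]2[C@@]3(C)C(OC)(OC)C[C@H]3[C@]2(C)C[C@@H](O[Si](C)(C)C(C)(C)C)[C@H]1CC(=O)OC(C)(C)C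
A4 | alternative 2 | C6-unoxidised primary amide (target skeleton with a C7 acetamide side chain and a C6 methylene) | NC(=O)C[C@H]1C/C=C(/C)[C@@H](OC(=O)c2ccccc2)C[C@H]2O[C@]2(C)C[C@H]1OC(=O)[C@@]1(C)O[C@@H]1C
A5 | alternative 2 | 13-nor lactone | C1C(=O)O[C@@H]2/C=C(/C)[C@@H](OC(=O)c3ccccc3)C[C@H]3O[C@]3(C)C[C@@H](OC(=O)[C@@]3(C)O[C@@H]3C)[C@@H]12
A6 | alternative 3 | open-chain Z-enal oxime with terminal vinyl group | O=C1C[C@H]([C@H](O[Si](C)(C)C(C)(C)C)C[C@@](C)(O[Si](CC)(CC)CC)C=C)[C@@H](/C=C(/C)C=NO)O1
A7 | alternative 3 | nitrile oxide derived from A6 | O=C1C[C@H]([C@H](O[Si](C)(C)C(C)(C)C)C[C@@](C)(O[Si](CC)(CC)CC)C=C)[C@@H](/C=C(/C)C#[N+][O-])O1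
A8 | alternative 3 | isoxazoline-bridged ten-membered lactone | O=C1C[C@@H]2[C@H](O[Si](C)(C)C(C)(C)C)C[C@@](C)(O[Si](CC)(CC)CC)[C@@H]3CC(=NO3)/C(C)=C\[C@H]2O1
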